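Labdane numbering is used (ring A: C1–C5, C10; ring B: C5–C10). Everything rests on closing ring A through the C1–C2 bond in a gold(I)-triggered cationic bicyclisation. The precursor is a trans,trans-trisubstituted γ-lactone (C18–O–C6 bridge, later reduced to the 18- and 6-hydroxyls) carrying an ethynyl group (C2≡C3) on quaternary C4, an isopropenyl group (C1=C10) on C5 and an (E)-alkenyl ketone arm on C6. π-Activation lets C1 attack C2 (6-endo-dig); the tertiary C10 cation is captured by C8=C9 and the C13 carbonyl, closing rings A and B and setting C10, C9 and C8. The step exploits the unfunctionalised C1–C2–C3 bridge between quaternary C4 and C10: the residual C2=C3 alkene is simply hydrogenated.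

Key step: step 10

Remarks and assumptions
* Locants: decalin C1–C10; C4 carries β-CH3 and the α-CH2OH carbon C18; C8 and C10 carry CH3; side chain C9–C11–C12–C13(CH3)=C14–C15(OH)–C16 (C16 is the butenolide CH–O).
* (E)-Geranylacetone is taken as the commercial single E isomer.
* Compounds 2 and 3 are racemic at one centre and 11 is a C4-epimer mixture; these centres are destroyed or re-set later.
* The (R)-BINOL titanium catalyst of step 16 is assumed to deliver the (15S,16S) adduct; if a model enal shows the opposite sense, (S)-BINOL is used.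

Step 1
Reactants: 1 (E)-geranylacetone [(5E)-6,10-dimethylundeca-5,9-dien-2-one]
Product: 3 (5E)-9,10-epoxy-6,10-dimethylundec-5-en-2-one (racemic at the epoxide), via bromohydrin 2 (not isolated)
Conditions: NBS, THF–H2O, 0 °C; then K2CO3, MeOH, rt
Reagents that add atoms: water, O (N-bromosuccinimide, O=C1CCC(=O)N1Br, supplies the Br of 2 only)
Why: Bromonium formation on the more exposed terminal trisubstituted alkene in aqueous medium gives the Markovnikov bromohydrin, which closes to the epoxide under base (halohydrin route, intramolecular Williamson etherification).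

Step 2
Reactants: 3 (5E)-9,10-epoxy-6,10-dimethylundec-5-en-2-one
Product: 4 (4E)-4-methyl-8-oxonon-4-enal
Conditions: H5IO6, THF–Et2O, 0 °C
Reagents that add atoms: none
Why: Periodic acid hydrolyses the epoxide and cleaves the glycol (Malaprade-type cleavage) to the aldehyde and acetone without touching the (E)-alkene or the methyl ketone.

Step 3
Reactants: 4 (4E)-4-methyl-8-oxonon-4-enal
Product: 6 ethyl (2Z,4S,6E)-2,6-dimethyl-10-oxo-4-[(phenylamino)oxy]undeca-2,6-dienoate, via aminoxy aldehyde 5 (not isolated)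
Conditions: D-proline (20 mol %), PhNO, MeCN, −20 °C; then added to (CF3CH2O)2P(O)CH(CH3)CO2Et, KHMDS, 18-crown-6, THF, −78 °C
Reagents that add atoms: nitrosobenzene, O=Nc1ccccc1; ethyl 2-[bis(2,2,2-trifluoroethoxy)phosphoryl]propanoate, CCOC(=O)C(C)P(=O)(OCC(F)(F)F)OCC(F)(F)F
Why: Proline enamine catalysis delivers the nitroso oxygen to one enantioface (organocatalytic α-aminoxylation; D-proline should give the 2S centre that becomes C6), and the crude aldehyde is trapped at once in a Z-selective Still–Gennari Horner–Wadsworth–Emmons olefination before it can epimerise.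

Step 4
Reactants: 6 ethyl (2Z,4S,6E)-2,6-dimethyl-10-oxo-4-[(phenylamino)oxy]undeca-2,6-dienoate
Product: 8 (5S)-3-methyl-5-[(2E)-2-methyl-6-oxohept-2-en-1-yl]furan-2(5H)-one, via hydroxy ester 7 (not isolated)
Conditions: Cu(OAc)2 (0.3 equiv), EtOH, rt; then PPTS, toluene, 60 °C
Reagents that add atoms: none
Why: Copper(II)-mediated N–O cleavage frees the γ-hydroxyl, which lactonises onto the cis-disposed ester (Z geometry) to the α-methylbutenolide.

Step 5
Reactants: 8 (5S)-3-methyl-5-[(2E)-2-methyl-6-oxohept-2-en-1-yl]furan-2(5H)-one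
Product: 9 (5S)-3-methyl-5-[(2E)-2-methyl-5-(2-methyl-1,3-dioxolan-2-yl)pent-2-en-1-yl]furan-2(5H)-one
Conditions: ethylene glycol, p-TsOH (cat.), benzene, reflux, Dean–Stark
Reagents that add atoms: ethylene glycol, OCCO
Why: Acid-catalysed acetalisation with azeotropic water removal masks the methyl ketone against the Grignard, enolate and diazo-anion steps that follow.

Step 6
Reactants: 9 (5S)-3-methyl-5-[(2E)-2-methyl-5-(2-methyl-1,3-dioxolan-2-yl)pent-2-en-1-yl]furan-2(5H)-one
Product: 11 (4S,5S)-3-methyl-5-[(2E)-2-methyl-5-(2-methyl-1,3-dioxolan-2-yl)pent-2-en-1-yl]-4-(prop-1-en-2-yl)dihydrofuran-2(3H)-one (C3 epimers), via silyl ketene acetal 10 (not isolated)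
Conditions: isopropenylMgBr, CuBr·SMe2 (cat.), TMSCl, THF, −78 to −40 °C; then aq NH4Cl/AcOH
Reagents that add atoms: isopropenylmagnesium bromide, CC(=C)[Mg]Br (chlorotrimethylsilane, C[Si](C)(C)Cl, supplies the silicon of 10 only)
Why: Copper-catalysed, TMSCl-accelerated conjugate addition of the isopropenyl Grignard occurs anti to the C6 side chain on the butenolide face, setting C5 trans to C6.

Step 7
Reactants: 11 (4S,5S)-3-methyl-5-[(2E)-2-methyl-5-(2-methyl-1,3-dioxolan-2-yl)pent-2-en-1-yl]-4-(prop-1-en-2-yl)dihydrofuran-2(3H)-one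
Product: 12 (3S,4R,5S)-3-(hydroxymethyl)-3-methyl-5-[(2E)-2-methyl-5-(2-methyl-1,3-dioxolan-2-yl)pent-2-en-1-yl]-4-(prop-1-en-2-yl)dihydrofuran-2(3H)-one
Conditions: LDA, THF, −78 °C; CH2O (g), −78 to −20 °C; then H2O
Reagents that add atoms: formaldehyde, C=O
Why: The lactone enolate undergoes aldol addition to monomeric formaldehyde on the face anti to the adjacent C5 isopropenyl group, creating quaternary C4 with the hydroxymethyl (future C3) trans and the methyl cis to that group.

Step 8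
Reactants: 12 (3S,4R,5S)-3-(hydroxymethyl)-3-methyl-5-[(2E)-2-methyl-5-(2-methyl-1,3-dioxolan-2-yl)pent-2-en-1-yl]-4-(prop-1-en-2-yl)dihydrofuran-2(3H)-one
Product: 13 (3S,4R,5S)-3-methyl-5-[(2E)-2-methyl-5-(2-methyl-1,3-dioxolan-2-yl)pent-2-en-1-yl]-2-oxo-4-(prop-1-en-2-yl)tetrahydrofuran-3-carbaldehyde
Conditions: TPAP (5 mol %), NMO, 4 Å MS, CH2Cl2, rt
Reagents that add atoms: none
Why: Ley–Griffith oxidation converts the neopentyl primary alcohol into the non-enolisable aldehyde under neutral conditions that spare ketal, alkenes and lactone.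

Step 9
Reactants: 13 (3S,4R,5S)-3-methyl-5-[(2E)-2-methyl-5-(2-methyl-1,3-dioxolan-2-yl)pent-2-en-1-yl]-2-oxo-4-(prop-1-en-2-yl)tetrahydrofuran-3-carbaldehyde
Product: 15 (3S,4R,5S)-3-ethynyl-3-methyl-5-[(2E)-2-methyl-6-oxohept-2-en-1-yl]-4-(prop-1-en-2-yl)dihydrofuran-2(3H)-one, via alkynyl ketal 14 (not isolated)
Conditions: TMSCHN2, LDA, THF, −78 °C to rt; then 1 M HCl, THF, rt
Reagents that add atoms: (trimethylsilyl)diazomethane, C[Si](C)(C)C=[N+]=[N-]; water, O
Why: Colvin homologation (lithiated trimethylsilyldiazomethane, Peterson-type elimination, 1,2-hydride shift of the alkylidene carbene) gives the terminal alkyne without the alkoxide that could deformylate the quaternary formyl lactone, and the acidic work-up hydrolyses the dioxolane.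

Step 10
Reactants: 15 (3S,4R,5S)-3-ethynyl-3-methyl-5-[(2E)-2-methyl-6-oxohept-2-en-1-yl]-4-(prop-1-en-2-yl)dihydrofuran-2(3H)-one
Product: 17 (4R,5R,6S,8R,9R,10S)-8α-hydroxy-13-oxo-14,15-dinorlabd-2-en-18,6α-olide, via cyclic enol ether 16 (not isolated)
Conditions: (JohnPhos)Au(NCMe)SbF6 (5 mol %), CH2Cl2, 0 °C to rt; then 1 M HCl, THF, 0 °C
Reagents that add atoms: water, O
Why: Cationic gold(I) π-activates the terminal alkyne and the isopropenyl CH2 (C1) attacks the alkyne terminus C2 in a 6-endo-dig mode, giving a vinyl-gold at C3 and a tertiary C10 cation; this is trapped by the (E)-C8=C9 alkene in a 6-endo-trig closure, and the C8 cation is captured by the C13 carbonyl oxygen to a six-membered oxocarbenium ion that loses a proton (protodeauration of C3) and is hydrolysed on work-up. The closest known reaction type is the gold(I)-catalysed alkyne-initiated polyene (1,5-enyne) cyclisation with heteroatom termination. Ring A closes trans-fused to the lactone and ring B through a chair–chair array: anti addition across C1=C10 should place the incoming C9 equatorial and the C10 methyl axial (trans to the existing C5–H), and the E geometry of C8=C9 should put the C9 side chain equatorial and the C8 oxygen equatorial (α) with the C8 methyl axial. The existing C4, C5 and C6 centres, locked in the trans,trans-lactone, thus control C10, C9 and C8. The step needs 6-endo-dig over 5-exo-dig attack and capture of the C10 cation before proton loss; the tertiary character of C10, the quaternary C4 (no 1,2-hydride shift possible) and the six-membered reach of the C8=C9 alkene should secure both.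

Step 11
Reactants: 17 (4R,5R,6S,8R,9R,10S)-8α-hydroxy-13-oxo-14,15-dinorlabd-2-en-18,6α-olide
Product: 18 (4R,5R,6S,8R,9R,10S)-8α-hydroxy-13-oxo-14,15-dinorlabdan-18,6α-olide
Conditions: H2 (1 atm), 10 % Pd/C, EtOAc, rt
Reagents that add atoms: none
Why: Heterogeneous hydrogenation saturates the only C=C (cis-disubstituted C2=C3), leaving ketone, lactone and tertiary alcohol untouched.

Step 12
Reactants: 18 (4R,5R,6S,8R,9R,10S)-8α-hydroxy-13-oxo-14,15-dinorlabdan-18,6α-olide
Product: 19 (13E)-8α-hydroxy-15-[methoxy(methyl)amino]-15-oxolabd-13-en-18,6α-olide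
Conditions: (EtO)2P(O)CH2C(O)N(OMe)Me, NaH, THF, 0 °C to reflux
Reagents that add atoms: diethyl [2-(methoxy(methyl)amino)-2-oxoethyl]phosphonate, CCOP(=O)(OCC)CC(=O)N(C)OC
Why: Horner–Wadsworth–Emmons olefination of the methyl ketone should favour the E trisubstituted enamide (longer chain trans to the amide), and the poorly electrophilic Weinreb enamide resists oxa-Michael attack by the C8 alkoxide.

Step 13
Reactants: 19 (13E)-8α-hydroxy-15-[methoxy(methyl)amino]-15-oxolabd-13-en-18,6α-olide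
Product: 20 (13E)-6α,8α,18-trihydroxylabd-13-en-15-al
Conditions: LiAlH4, THF, −20 to 0 °C; Rochelle salt work-up
Reagents that add atoms: none
Why: Hydride reduces the lactone to the 6,18-diol while the Weinreb amide stops at the chelated tetrahedral intermediate, which releases the (E)-enal only on aqueous work-up (Weinreb amide reduction).

Step 14
Reactants: 20 (13E)-6α,8α,18-trihydroxylabd-13-en-15-al
Product: 21 (13E)-6α,8α,18-tris(trimethylsilyloxy)labd-13-en-15-al
Conditions: 1-(trimethylsilyl)imidazole, CH2Cl2, rt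
Reagents that add atoms: 1-(trimethylsilyl)imidazole, C[Si](C)(C)n1ccnc1
Why: The N-silylimidazole silylates the primary, secondary and hindered tertiary hydroxyls under neutral conditions without enolising the enal, so that no free OH can exchange with the titanium catalyst of step 16.

Step 15
Reactants: 22 4-methylfuran-2(5H)-one
Product: 23 4-methyl-2-(trimethylsilyloxy)furan
Conditions: TMSOTf, Et3N, Et2O, 0 °C
Reagents that add atoms: trimethylsilyl triflate, C[Si](C)(C)OS(=O)(=O)C(F)(F)F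
Why: Soft enolisation and O-silylation of the butenolide give the aromatic 2-silyloxyfuran (silyl dienol ether formation).

Step 16
Reactants: 21 (13E)-6α,8α,18-tris(trimethylsilyloxy)labd-13-en-15-al; 23 4-methyl-2-(trimethylsilyloxy)furan
Product: 25 (5S)-5-{(1S,2E)-1-hydroxy-3-methyl-5-[(4R,5R,6S,8R,9R,10S)-6,8-dihydroxy-4-(hydroxymethyl)-4,8,10-trimethyldecalin-9-yl]pent-2-en-1-yl}-4-methylfuran-2(5H)-one (CNP0255788.1), via silylated aldol adduct 24 (not isolated)
Conditions: Ti(OiPr)4/(R)-BINOL (20 mol %), Et2O, −20 °C; then 1 M HCl, THF–MeOH, 0 °C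
Reagents that add atoms: none
Why: Catalytic enantioselective vinylogous Mukaiyama aldol addition, in which the silyloxyfuran attacks through C5 (γ) the titanium–BINOL-activated aldehyde via an open transition state that should favour the threo (like) adduct while the catalyst selects the aldehyde face, so that C15 and C16 are both set S; dilute acid then removes all TMS groups.

Compound list
1 | (E)-geranylacetone, (5E)-6,10-dimethylundeca-5,9-dien-2-one | CC(=O)CC/C=C(\C)CCC=C(C)C | starting material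
2 | (5E)-9-bromo-10-hydroxy-6,10-dimethylundec-5-en-2-one (racemic) | CC(=O)CC/C=C(\C)CCC(Br)C(C)(C)O | intermediate (not isolated)
3 | (5E)-9,10-epoxy-6,10-dimethylundec-5-en-2-one (racemic) | CC(=O)CC/C=C(\C)CCC1OC1(C)C | intermediate
4 | (4E)-4-methyl-8-oxonon-4-enal | CC(=O)CC/C=C(\C)CCC=O | intermediate
5 | (2S,4E)-4-methyl-8-oxo-2-[(phenylamino)oxy]non-4-enal | CC(=O)CC/C=C(\C)C[C@H](ONc1ccccc1)C=O | intermediate (not isolated)
6 | ethyl (2Z,4S,6E)-2,6-dimethyl-10-oxo-4-[(phenylamino)oxy]undeca-2,6-dienoate | CCOC(=O)/C(C)=C\[C@@H](ONc1ccccc1)C/C(C)=C/CCC(C)=O | intermediate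
7 | ethyl (2Z,4S,6E)-4-hydroxy-2,6-dimethyl-10-oxoundeca-2,6-dienoate | CCOC(=O)/C(C)=C\[C@@H](O)C/C(C)=C/CCC(C)=O | intermediate (not isolated)
8 | (5S)-3-methyl-5-[(2E)-2-methyl-6-oxohept-2-en-1-yl]furan-2(5H)-one | O=C1O[C@@H](C/C(C)=C/CCC(C)=O)C=C1C | intermediate
9 | (5S)-3-methyl-5-[(2E)-2-methyl-5-(2-methyl-1,3-dioxolan-2-yl)pent-2-en-1-yl]furan-2(5H)-one | O=C1O[C@@H](C/C(C)=C/CCC2(C)OCCO2)C=C1C | intermediate
10 | trimethylsilyl ketene acetal of 11, (4R,5S)-configured 2-(trimethylsilyloxy)-4,5-dihydrofuran | C[Si](C)(C)OC1=C(C)[C@@H](C(C)=C)[C@H](C/C(C)=C/CCC2(C)OCCO2)O1 | intermediate (not isolated)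
11 | (4S,5S)-3-methyl-5-[(2E)-2-methyl-5-(2-methyl-1,3-dioxolan-2-yl)pent-2-en-1-yl]-4-(prop-1-en-2-yl)dihydrofuran-2(3H)-one (C3 epimers) | O=C1O[C@@H](C/C(C)=C/CCC2(C)OCCO2)[C@H](C(C)=C)C1C | intermediate
12 | (3S,4R,5S)-3-(hydroxymethyl)-3-methyl-5-[(2E)-2-methyl-5-(2-methyl-1,3-dioxolan-2-yl)pent-2-en-1-yl]-4-(prop-1-en-2-yl)dihydrofuran-2(3H)-one | O=C1O[C@@H](C/C(C)=C/CCC2(C)OCCO2)[C@H](C(C)=C)[C@@]1(C)CO | intermediate
13 | (3S,4R,5S)-3-methyl-5-[(2E)-2-methyl-5-(2-methyl-1,3-dioxolan-2-yl)pent-2-en-1-yl]-2-oxo-4-(prop-1-en-2-yl)tetrahydrofuran-3-carbaldehyde | O=C1O[C@@H](C/C(C)=C/CCC2(C)OCCO2)[C@H](C(C)=C)[C@@]1(C)C=O | intermediate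
14 | (3S,4R,5S)-3-ethynyl-3-methyl-5-[(2E)-2-methyl-5-(2-methyl-1,3-dioxolan-2-yl)pent-2-en-1-yl]-4-(prop-1-en-2-yl)dihydrofuran-2(3H)-one | O=C1O[C@@H](C/C(C)=C/CCC2(C)OCCO2)[C@H](C(C)=C)[C@@]1(C)C#C | intermediate (not isolated)
15 | (3S,4R,5S)-3-ethynyl-3-methyl-5-[(2E)-2-methyl-6-oxohept-2-en-1-yl]-4-(prop-1-en-2-yl)dihydrofuran-2(3H)-one | O=C1O[C@@H](C/C(C)=C/CCC(C)=O)[C@H](C(C)=C)[C@@]1(C)C#C | intermediate
16 | (4R,5R,6S,8R,9R,10S)-8α,13-epoxy-14,15-dinorlabda-2,12-dien-18,6α-olide (cyclic enol ether) | CC1=CC[C@@H]2[C@@]3(C)CC=C[C@@](C)(C(=O)O4)[C@@H]3[C@@H]4C[C@@]2(C)O1 | intermediate (not isolated)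
17 | (4R,5R,6S,8R,9R,10S)-8α-hydroxy-13-oxo-14,15-dinorlabd-2-en-18,6α-olide | CC(=O)CC[C@@H]1[C@@]2(C)CC=C[C@@](C)(C(=O)O3)[C@@H]2[C@@H]3C[C@@]1(C)O | intermediate
18 | (4R,5R,6S,8R,9R,10S)-8α-hydroxy-13-oxo-14,15-dinorlabdan-18,6α-olide | CC(=O)CC[C@@H]1[C@@]2(C)CCC[C@@](C)(C(=O)O3)[C@@H]2[C@@H]3C[C@@]1(C)O | intermediate
19 | (13E)-8α-hydroxy-15-[methoxy(methyl)amino]-15-oxolabd-13-en-18,6α-olide | CON(C)C(=O)/C=C(\C)CC[C@@H]1[C@@]2(C)CCC[C@@](C)(C(=O)O3)[C@@H]2[C@@H]3C[C@@]1(C)O | intermediate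
20 | (13E)-6α,8α,18-trihydroxylabd-13-en-15-al | O=C/C=C(\C)CC[C@@H]1[C@@]2(C)CCC[C@@](C)(CO)[C@@H]2[C@@H](O)C[C@@]1(C)O | intermediate
21 | (13E)-6α,8α,18-tris(trimethylsilyloxy)labd-13-en-15-al | O=C/C=C(\C)CC[C@@H]1[C@@]2(C)CCC[C@@](C)(CO[Si](C)(C)C)[C@@H]2[C@@H](O[Si](C)(C)C)C[C@@]1(C)O[Si](C)(C)C | intermediate
22 | 4-methylfuran-2(5H)-one | CC1=CC(=O)OC1 | starting material
23 | 4-methyl-2-(trimethylsilyloxy)furan | Cc1coc(O[Si](C)(C)C)c1 | intermediate
24 | 6,8,15,18-tetrakis(trimethylsilyl) ether of 25 | CC1=CC(=O)O[C@@H]1[C@@H](O[Si](C)(C)C)/C=C(\C)CC[C@@H]1[C@@]2(C)CCC[C@@](C)(CO[Si](C)(C)C)[C@@H]2[C@@H](O[Si](C)(C)C)C[C@@]1(C)O[Si](C)(C)C | intermediate (not isolated)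
25 | CNP0255788.1, (13E,15S,16S)-6α,8α,15,18-tetrahydroxy labdane-type sesterterpenoid butenolide | CC1=CC(=O)O[C@@H]1[C@@H](O)/C=C(\C)CC[C@@H]1[C@@]2(C)CCC[C@@](C)(CO)[C@@H]2[C@@H](O)C[C@@]1(C)O | target

Total step count: 16. Longest linear sequence: 15 (steps 1–14 and 16).

Steps most likely to fail

Step 10 (key bicyclisation). The tertiary C10 cation may lose a proton before the C8=C9 alkene engages, which would interrupt the cascade, or ring B may close cis. The fallback sets out from 15 and returns at 17, and separates the two ring closures. Gold(I)-catalysed 6-endo-dig methoxycyclisation of 15 in CH2Cl2–MeOH should capture the C10 cation as its tertiary methyl ether, giving the ring-A-closed (8E)-10-methoxy-13-oxo-9,10-seco-14,15-dinorlabda-2,8-dien-18,6α-olide F1. Ionisation of this ether with SnCl4 in CH2Cl2 at −78 °C should then close ring B by a classical cation–olefin cyclisation onto C8=C9 with ketone termination (the mode by which monocyclic terpenoid cations give trans-decalins). Aqueous acid hydrolysis of the enol ether 16 gives 17.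

Step 16 (vinylogous aldol). Facial discrimination at the aldehyde and at C5 of the furan may be insufficient, giving the wrong threo/erythro ratio or absolute sense. The fallback sets out from 20 and returns at 25, and sets both centres by reagent control before closing the butenolide by metathesis.
* Silylation of 20 (TESOTf, 2,6-lutidine, −78 °C) gives the tris(triethylsilyl) enal F6.
* Alkoxyallylboration with (Z)-[3-(4-methoxybenzyloxy)-2-methylallyl]diisopinocampheylborane (the Ipc antipode that gives 15S,16S) should give the syn (15S,16S)-15-hydroxy-16-(4-methoxybenzyloxy) isopropenyl adduct F7.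
* TESOTf gives the 15-O-triethylsilyl ether F8, and DDQ removes the PMB group to the 16-alcohol F9.
* Acryloyl chloride/Et3N gives the acrylate F10.
* Ring-closing metathesis (second-generation Ru catalyst, toluene, 80 °C) closes the 4-methylbutenolide to the tetrakis(triethylsilyl) ether of the target F11.
* HF·pyridine gives 25.

Step 12 (ketone olefination). E/Z control in the olefination of the methyl ketone may be poor, and the C8 alkoxide may interfere. The fallback sets out from 18 and returns at 20, and builds the trisubstituted alkene by carbometalation.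
* Kinetic enolisation of the methyl ketone (LDA, −78 °C) and trapping with ClP(O)(OEt)2 gives the terminal enol diethyl phosphate F2.
* Elimination in the same flask with LDA gives the terminal alkyne, 9-(but-3-yn-1-yl) hydroxy lactone F3.
* Negishi carboalumination (Me3Al, Cp2ZrCl2) followed by ethyl chloroformate gives ethyl (13E)-8α-hydroxylabd-13-en-18,6α-olid-15-oate F4 with defined E geometry.
* LiAlH4 reduces ester and lactone to (13E)-labd-13-ene-6α,8α,15,18-tetraol F5.
* MnO2 oxidises the allylic alcohol selectively to 20.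

Further compounds
F1 | step 10 | (8E)-10-methoxy-13-oxo-9,10-seco-14,15-dinorlabda-2,8-dien-18,6α-olide (ring A closed, C10 epimers) | O=C1O[C@@H](C/C(C)=C/CCC(C)=O)[C@H]2[C@@]1(C)C=CCC2(C)OC
F2 | step 12 | terminal enol diethyl phosphate of 18 | C=C(OP(=O)(OCC)OCC)CC[C@@H]1[C@@]2(C)CCC[C@@](C)(C(=O)O3)[C@@H]2[C@@H]3C[C@@]1(C)O
F3 | step 12 | terminal alkyne, 9-(but-3-yn-1-yl)-8α-hydroxy-18,6α-lactone | C#CCC[C@@H]1[C@@]2(C)CCC[C@@](C)(C(=O)O3)[C@@H]2[C@@H]3C[C@@]1(C)O
F4 | step 12 | ethyl (13E)-8α-hydroxylabd-13-en-18,6α-olid-15-oate | CCOC(=O)/C=C(\C)CC[C@@H]1[C@@]2(C)CCC[C@@](C)(C(=O)O3)[C@@H]2[C@@H]3C[C@@]1(C)O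
F5 | step 12 | (13E)-labd-13-ene-6α,8α,15,18-tetraol | OC/C=C(\C)CC[C@@H]1[C@@]2(C)CCC[C@@](C)(CO)[C@@H]2[C@@H](O)C[C@@]1(C)O
F6 | step 16 | (13E)-6α,8α,18-tris(triethylsilyloxy)labd-13-en-15-al | O=C/C=C(\C)CC[C@@H]1[C@@]2(C)CCC[C@@](C)(CO[Si](CC)(CC)CC)[C@@H]2[C@@H](O[Si](CC)(CC)CC)C[C@@]1(C)O[Si](CC)(CC)CC
F7 | step 16 | (15S,16S)-15-hydroxy-16-(4-methoxybenzyloxy)-17-methylene adduct (syn) | C=C(C)[C@H](OCc1ccc(OC)cc1)[C@@H](O)/C=C(\C)CC[C@@H]1[C@@]2(C)CCC[C@@](C)(CO[Si](CC)(CC)CC)[C@@H]2[C@@H](O[Si](CC)(CC)CC)C[C@@]1(C)O[Si](CC)(CC)CC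
F8 | step 16 | 15-O-triethylsilyl ether of F7 | C=C(C)[C@H](OCc1ccc(OC)cc1)[C@@H](O[Si](CC)(CC)CC)/C=C(\C)CC[C@@H]1[C@@]2(C)CCC[C@@](C)(CO[Si](CC)(CC)CC)[C@@H]2[C@@H](O[Si](CC)(CC)CC)C[C@@]1(C)O[Si](CC)(CC)CC
F9 | step 16 | 16-alcohol after PMB removal | C=C(C)[C@H](O)[C@@H](O[Si](CC)(CC)CC)/C=C(\C)CC[C@@H]1[C@@]2(C)CCC[C@@](C)(CO[Si](CC)(CC)CC)[C@@H]2[C@@H](O[Si](CC)(CC)CC)C[C@@]1(C)O[Si](CC)(CC)CC
F10 | step 16 | 16-O-acrylate | C=C(C)[C@H](OC(=O)C=C)[C@@H](O[Si](CC)(CC)CC)/C=C(\C)CC[C@@H]1[C@@]2(C)CCC[C@@](C)(CO[Si](CC)(CC)CC)[C@@H]2[C@@H](O[Si](CC)(CC)CC)C[C@@]1(C)O[Si](CC)(CC)CC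
F11 | step 16 | 6,8,15,18-tetrakis(triethylsilyl) ether of 25 | CC1=CC(=O)O[C@@H]1[C@@H](O[Si](CC)(CC)CC)/C=C(\C)CC[C@@H]1[C@@]2(C)CCC[C@@](C)(CO[Si](CC)(CC)CC)[C@@H]2[C@@H](O[Si](CC)(CC)CC)C[C@@]1(C)O[Si](CC)(CC)CC
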